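The target is cut at the C9–C11 ketone bond and at the glyceryl ester, which leaves a ring A keto acid that is dehydroabietic acid 1 read backwards: abietane C4 with its C18 carboxyl becomes C10/C9, C5–C6–C7 stay, and abietane C10 becomes the gem-dimethyl C4. In one operation RuO4 burns aromatic ring C of methyl ester 2 and thereby opens ring B: only the fusion carbons C8 and C9, bound to the sp3 carbons C7 and C10, survive as carboxyl groups in diacid monoester 3, while ring A with C4, C5 and C10 stays intact. The precursor 2 is simply the resin acid methyl ester, its ester marking the future C9.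

Key step: step 2

Remarks on the chemistry (assumptions):
- Atom labels follow abietane numbering up to the aldehyde/hydrazone stage and the numbering of the target afterwards.
- The ring carboxyl of 3 sits on a quaternary carbon and is treated as a tertiary, strongly hindered acid.
- Ring A of 3 would be meso if its two ring carboxyls were alike, so they are never brought to the same oxidation level, and conditions that could exchange ester and acid through a bridged anhydride are avoided.
- The CIP descriptors of the iodo ester and of glycidyl acetate differ from those of their precursors although no bond at the stereocentre is touched.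

Step 1
Reactants: 1 dehydroabietic acid
Product: 2 methyl dehydroabietate
Conditions: MeI, K2CO3, DMF, rt
Reagents that add atoms: iodomethane CI
Why: SN2 O-alkylation of the carboxylate esterifies the hindered tertiary acid, for which Fischer conditions would be too slow; no stereocentre is involved.

Step 2
Reactants: 2 methyl dehydroabietate
Product: 3 3-[(1R,2S,6R)-2-carboxy-6-(methoxycarbonyl)-2,6-dimethylcyclohexyl]propanoic acid
Conditions: RuCl3·xH2O (5 mol %), NaIO4 (20 equiv), CCl4/MeCN/H2O (2:2:3), rt
Reagents that add atoms: sodium periodate [Na+].[O-]I(=O)(=O)=O (oxygen, relayed through RuO4); water O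
Why: RuO4, regenerated from RuCl3 by periodate, adds across the C=C bonds of ring C in [3+2] fashion to give ruthenate diesters that fragment, and the resulting diols, diketones and keto acids are cleaved in turn until every ring carbon has reached the carboxyl or CO2 level. The closest known reaction type is the RuCl3/NaIO4 degradation of an alkyl-substituted benzene ring to a carboxylic acid. No ring is closed (ring B is opened) and no stereocentre is formed: abietane C4 and C10 are quaternary and C5–H is not alpha to any carbonyl, so all three are carried through unchanged. C8 and C9 survive because their sp3 neighbours C7 and C10 cannot be cleaved further, whereas C13 should leave with its isopropyl group as 2-methylpropanoic acid and C11, C12 and C14 as CO2. The selectivity needed is arene attack in preference to oxidation of the benzylic C7 methylene; the electron-rich trialkylated ring, acetonitrile as co-solvent (it keeps ruthenium from being trapped as carboxylate complexes) and a large excess of periodate should secure it, and the tertiary methyl ester is inert.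

Step 3
Reactants: 3 diacid monoester
Product: 4 (1S,2R,3R)-2-(3-methoxy-3-oxopropyl)-3-(methoxycarbonyl)-1,3-dimethylcyclohexane-1-carboxylic acid
Conditions: MeOH, H2SO4 (cat.), rt
Reagents that add atoms: methanol CO
Why: Fischer esterification under mild acid catalysis is limited to the unhindered primary chain carboxyl, since the ring carboxyl on quaternary abietane C10 does not reach the tetrahedral intermediate at a useful rate; the mild conditions also exclude ester/acid exchange between the two ring carboxyls.

Step 4
Reactants: 4 ring acid diester
Product: 5 methyl (1R,2R,3S)-3-(hydroxymethyl)-2-(3-methoxy-3-oxopropyl)-1,3-dimethylcyclohexane-1-carboxylate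
Conditions: BH3·SMe2, THF, 0 °C to rt; MeOH quench
Reagents that add atoms: none
Why: chemoselective borane reduction takes a free carboxylic acid through its acyloxyborane far faster than either methyl ester, so only the ring carboxyl should become CH2OH; a neutral methanolic quench and prompt use avoid lactonisation onto the cis ring ester.

Step 5
Reactants: 5 hydroxy diester
Product: 6 methyl (1R,2R,3S)-3-formyl-2-(3-methoxy-3-oxopropyl)-1,3-dimethylcyclohexane-1-carboxylate
Conditions: Dess–Martin periodinane, pyridine, CH2Cl2, 0 °C to rt
Reagents that add atoms: none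
Why: Dess–Martin oxidation should convert the hindered primary alcohol to the non-enolisable aldehyde under neutral conditions that leave both esters untouched.

Step 6
Reactants: 6 aldehyde diester
Product: 8 (1R,2R)-2-(2-carboxyethyl)-1,3,3-trimethylcyclohexane-1-carboxylic acid, via hydrazone 7 (not isolated)
Conditions: N2H4·H2O, diethylene glycol, 80 °C; then KOH, 130 to 200 °C (water and excess hydrazine distilled off); aq. HCl
Reagents that add atoms: hydrazine hydrate NN.O (nitrogen held in intermediate 7 only); potassium hydroxide [K+].[OH-] (oxygen of the two freed carboxyl groups)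
Why: Wolff–Kishner reduction in the Huang-Minlon modification should turn the hindered aldehyde into the second methyl of the gem-dimethyl group by base-induced loss of N2 from the hydrazone, while the hot KOH saponifies both methyl esters in the same flask, including the hindered ring ester that has to be freed anyway; no centre can epimerise because C5–H is not alpha to a carbonyl.

Step 7
Reactants: 8 diacid
Product: 9 (1R,2R)-2-{3-[methoxy(methyl)amino]-3-oxopropyl}-1,3,3-trimethylcyclohexane-1-carboxylic acid
Conditions: MeNHOMe·HCl, EDC·HCl (1.2 equiv), HOBt, iPr2NEt, CH2Cl2, 0 °C to rt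
Reagents that add atoms: N,O-dimethylhydroxylamine hydrochloride CNOC.Cl
Why: carbodiimide/HOBt amidation should deliver the Weinreb amide only at the primary chain carboxyl, because the ring carboxyl on quaternary C10, flanked by C5 and the gem-dimethyl C4, is not attacked by the amine even if it is activated and returns as the free acid on work-up.

Step 8
Reactants: 9 Weinreb amide acid
Product: 10 (1R,2R)-1,3,3-trimethyl-2-(3-oxobutyl)cyclohexane-1-carboxylic acid
Conditions: MeMgBr (3.5 equiv), THF, −10 to 0 °C; aq. HCl
Reagents that add atoms: methylmagnesium bromide C[Mg]Br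
Why: Weinreb ketone synthesis: the first equivalent of Grignard reagent converts the ring acid to an inert magnesium carboxylate and the next adds once to the amide, whose chelated tetrahedral intermediate releases the C8 methyl ketone only on acidic work-up.

Step 9
Reactants: 11 (R)-3-methylglutaric acid monomethyl ester
Product: 12 methyl (3R)-5-hydroxy-3-methylpentanoate
Conditions: BH3·SMe2, THF, −10 °C to rt; MeOH quench
Reagents that add atoms: none
Why: chemoselective borane reduction of the free carboxyl beside the methyl ester fixes which end of the glutarate becomes C11, so the untouched stereocentre becomes C13 with the required R configuration; crude use of the product avoids lactonisation.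

Step 10
Reactants: 12 hydroxy ester
Product: 13 methyl (3S)-5-iodo-3-methylpentanoate
Conditions: I2, PPh3, imidazole, CH2Cl2, 0 °C to rt
Reagents that add atoms: iodine II
Why: Appel-type iodination replaces the primary hydroxyl by iodide through the alkoxyphosphonium salt (SN2 at CH2) two carbons away from the stereocentre, whose descriptor changes to S only through the CIP rank of the iodoethyl arm.

Step 11
Reactants: 10 keto acid; 13 iodo ester
Product: 16 methyl (3R)-3-methyl-6-oxo-6-[(1R,2R)-1,3,3-trimethyl-2-(3-oxobutyl)cyclohexyl]hexanoate, via acid chloride 14 (not isolated), via alkylzinc iodide 15 (not isolated)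
Conditions: (a) 10, (COCl)2, DMF (cat.), CH2Cl2, 0 °C to rt, evaporate; (b) 13, Zn dust (activated with BrCH2CH2Br and Me3SiCl), LiCl, THF, 40 °C; (c) 14 + 15, Pd(PPh3)4 (5 mol %), THF, 0 °C to rt
Reagents that add atoms: oxalyl chloride ClC(=O)C(Cl)=O (chlorine of intermediate 14 only); zinc [Zn] (metal of intermediate 15 only)
Why: Negishi-type acylation: zerovalent palladium inserts into the C–Cl bond of the tertiary acyl chloride, the ester-bearing primary alkylzinc iodide transmetalates and reductive elimination forges the C9–C11 bond, while the organozinc is too mild to add to the methyl ketone, the ester or the product ketone.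

Step 12
Reactants: 16 diketo ester
Product: 17 (3R)-3-methyl-6-oxo-6-[(1R,2R)-1,3,3-trimethyl-2-(3-oxobutyl)cyclohexyl]hexanoic acid
Conditions: LiOH·H2O, THF/H2O (3:1), 0 °C to rt; aq. HCl to pH 3
Reagents that add atoms: lithium hydroxide [Li+].[OH-]
Why: saponification of the unhindered primary methyl ester is fast at low temperature, where the two ketones (one shielded by quaternary C10) should not undergo aldol closure, and neither C13 nor the ring centres lie alpha to a carbonyl.

Step 13
Reactants: 18 (R)-glycidol
Product: 19 (S)-glycidyl acetate
Conditions: Ac2O, Et3N, DMAP (cat.), CH2Cl2, 0 °C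
Reagents that add atoms: acetic anhydride CC(=O)OC(C)=O
Why: DMAP-catalysed O-acylation of the primary alcohol leaves the epoxide and its stereocentre untouched; the descriptor becomes S only through the CIP rank of the acetoxymethyl group.

Step 14
Reactants: 17 diketo acid; 19 (S)-glycidyl acetate
Product: 20 (2R)-3-(acetyloxy)-2-hydroxypropyl (3R)-3-methyl-6-oxo-6-[(1R,2R)-1,3,3-trimethyl-2-(3-oxobutyl)cyclohexyl]hexanoate
Conditions: Bu4NBr (10 mol %), 19 (1.5 equiv), MeCN, 80 °C
Reagents that add atoms: none
Why: onium-salt-catalysed ring opening of a terminal epoxide by a carboxylic acid: the carboxylate (directly or through the bromohydrin) attacks the unsubstituted epoxide carbon in SN2 fashion, so the glycidyl stereocentre is not touched and should become the 2R carbinol between the new ester and the acetate.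

Compound list
1 | dehydroabietic acid, (1R,4aS,10aR)-1,4a-dimethyl-7-(propan-2-yl)-1,2,3,4,4a,9,10,10a-octahydrophenanthrene-1-carboxylic acid | CC(C)c1ccc2c(c1)CC[C@@H]1[C@]2(C)CCC[C@@]1(C)C(=O)O | starting material
2 | methyl dehydroabietate (methyl ester of 1) | CC(C)c1ccc2c(c1)CC[C@@H]1[C@]2(C)CCC[C@@]1(C)C(=O)OC | intermediate
3 | 3-[(1R,2S,6R)-2-carboxy-6-(methoxycarbonyl)-2,6-dimethylcyclohexyl]propanoic acid | OC(=O)CC[C@@H]1[C@@](C)(C(=O)O)CCC[C@@]1(C)C(=O)OC | intermediate
4 | (1S,2R,3R)-2-(3-methoxy-3-oxopropyl)-3-(methoxycarbonyl)-1,3-dimethylcyclohexane-1-carboxylic acid | COC(=O)CC[C@@H]1[C@@](C)(C(=O)O)CCC[C@@]1(C)C(=O)OC | intermediate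
5 | methyl (1R,2R,3S)-3-(hydroxymethyl)-2-(3-methoxy-3-oxopropyl)-1,3-dimethylcyclohexane-1-carboxylate | COC(=O)CC[C@@H]1[C@@](C)(CO)CCC[C@@]1(C)C(=O)OC | intermediate
6 | methyl (1R,2R,3S)-3-formyl-2-(3-methoxy-3-oxopropyl)-1,3-dimethylcyclohexane-1-carboxylate | COC(=O)CC[C@@H]1[C@@](C)(C=O)CCC[C@@]1(C)C(=O)OC | intermediate
7 | methyl (1R,2R,3S)-3-[(E)-hydrazinylidenemethyl]-2-(3-methoxy-3-oxopropyl)-1,3-dimethylcyclohexane-1-carboxylate | COC(=O)CC[C@@H]1[C@@](C)(/C=N/N)CCC[C@@]1(C)C(=O)OC | intermediate (not isolated)
8 | (1R,2R)-2-(2-carboxyethyl)-1,3,3-trimethylcyclohexane-1-carboxylic acid | OC(=O)CC[C@@H]1C(C)(C)CCC[C@@]1(C)C(=O)O | intermediate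
9 | (1R,2R)-2-{3-[methoxy(methyl)amino]-3-oxopropyl}-1,3,3-trimethylcyclohexane-1-carboxylic acid | CON(C)C(=O)CC[C@@H]1C(C)(C)CCC[C@@]1(C)C(=O)O | intermediate
10 | (1R,2R)-1,3,3-trimethyl-2-(3-oxobutyl)cyclohexane-1-carboxylic acid | CC(=O)CC[C@@H]1C(C)(C)CCC[C@@]1(C)C(=O)O | intermediate
11 | (R)-3-methylglutaric acid monomethyl ester, (3R)-5-methoxy-3-methyl-5-oxopentanoic acid | OC(=O)C[C@@H](C)CC(=O)OC | starting material
12 | methyl (3R)-5-hydroxy-3-methylpentanoate | OCC[C@@H](C)CC(=O)OC | intermediate
13 | methyl (3S)-5-iodo-3-methylpentanoate | ICC[C@@H](C)CC(=O)OC | intermediate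
14 | (1R,2R)-1,3,3-trimethyl-2-(3-oxobutyl)cyclohexane-1-carbonyl chloride | CC(=O)CC[C@@H]1C(C)(C)CCC[C@@]1(C)C(Cl)=O | intermediate (not isolated)
15 | [(3S)-5-methoxy-3-methyl-5-oxopentyl]zinc iodide | I[Zn]CC[C@@H](C)CC(=O)OC | intermediate (not isolated)
16 | methyl (3R)-3-methyl-6-oxo-6-[(1R,2R)-1,3,3-trimethyl-2-(3-oxobutyl)cyclohexyl]hexanoate | CC(=O)CC[C@@H]1C(C)(C)CCC[C@@]1(C)C(=O)CC[C@@H](C)CC(=O)OC | intermediate
17 | (3R)-3-methyl-6-oxo-6-[(1R,2R)-1,3,3-trimethyl-2-(3-oxobutyl)cyclohexyl]hexanoic acid | CC(=O)CC[C@@H]1C(C)(C)CCC[C@@]1(C)C(=O)CC[C@@H](C)CC(=O)O | intermediate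
18 | (R)-glycidol, (2R)-oxiran-2-ylmethanol | OC[C@@H]1CO1 | starting material
19 | (S)-glycidyl acetate, (2S)-oxiran-2-ylmethyl acetate | CC(=O)OC[C@@H]1CO1 | intermediate
20 | CNP0140002.1, (2R)-3-(acetyloxy)-2-hydroxypropyl (3R)-3-methyl-6-oxo-6-[(1R,2R)-1,3,3-trimethyl-2-(3-oxobutyl)cyclohexyl]hexanoate | CC(=O)CC[C@@H]1C(C)(C)CCC[C@@]1(C)C(=O)CC[C@@H](C)CC(=O)OC[C@H](O)COC(C)=O | target

Total step count: 14. Longest linear sequence: 11 steps (steps 1 to 8, 11, 12 and 14, from dehydroabietic acid).

Steps most likely to fail

Step 2. The benzylic C7 methylene may be oxidised before the arene is cleaved, which deactivates the ring and in the end shortens the chain by one carbon, or the combustion of ring C may stall at partly oxidised fragments. The fallback sets out from 2 and comes back at 3; it makes ring C electron-rich before it is degraded. Friedel–Crafts acetylation (AcCl, AlCl3, CH2Cl2, 0 °C) at C12, ortho to the isopropyl group, should give methyl 12-acetyldehydroabietate F1. Baeyer–Villiger oxidation (mCPBA, CH2Cl2, rt) should then give methyl 12-acetoxydehydroabietate F2, and methanolysis (K2CO3, MeOH, rt) the phenol methyl 12-hydroxydehydroabietate F3. Ozonolysis of the phenol ring with oxidative work-up (O3, CH2Cl2/MeOH, −78 °C; then H2O2, HCO2H) attacks the activated arene much faster than the C7 methylene and should deliver the same diacid monoester 3.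

Step 11. Acyl transfer at the congested tertiary acyl chloride may be slow, so that the alkylzinc reagent is lost to protonation or homocoupling, or the acylpalladium intermediate may lose CO. The fallback sets out from 10 and 13 and comes back at 16. Chloride 14, made from 10 as before, and iodide 13 are combined directly in a nickel-catalysed reductive cross-electrophile ketone synthesis (NiCl2(dme), 4,4'-di-tert-butyl-2,2'-bipyridine, Mn powder, DMA, 0 °C to rt). The alkyl radical from 13 is captured by an acylnickel species, so no organozinc reagent is needed; the fallback makes no new compound (F0).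

Step 14. Attack at the internal epoxide carbon, or acyl migration in the hot, weakly basic medium, may contaminate the 1,3-diester with isomeric diacylglycerols. The fallback sets out from 17 and 18 and comes back at 20. The titanium-mediated opening of the free epoxy alcohol (Ti(OiPr)4, CH2Cl2, rt), which directs the carboxylic acid to the terminal carbon C3 of (R)-glycidol, should give the monoacylglycerol (2R)-2,3-dihydroxypropyl (3R)-3-methyl-6-oxo-6-[(1R,2R)-1,3,3-trimethyl-2-(3-oxobutyl)cyclohexyl]hexanoate F4. Selective acetylation of its primary hydroxyl (AcCl, 2,4,6-collidine, CH2Cl2, −78 °C) then leads to 20.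

Further compounds
F1 | step 2 | methyl 12-acetyldehydroabietate | CC(C)c1cc2CC[C@@H]3[C@](C)(CCC[C@@]3(C)C(=O)OC)c2cc1C(C)=O
F2 | step 2 | methyl 12-acetoxydehydroabietate | CC(C)c1cc2CC[C@@H]3[C@](C)(CCC[C@@]3(C)C(=O)OC)c2cc1OC(C)=O
F3 | step 2 | methyl 12-hydroxydehydroabietate | CC(C)c1cc2CC[C@@H]3[C@](C)(CCC[C@@]3(C)C(=O)OC)c2cc1O
F0 | step 11 | none | none
F4 | step 14 | (2R)-2,3-dihydroxypropyl (3R)-3-methyl-6-oxo-6-[(1R,2R)-1,3,3-trimethyl-2-(3-oxobutyl)cyclohexyl]hexanoate | CC(=O)CC[C@@H]1C(C)(C)CCC[C@@]1(C)C(=O)CC[C@@H](C)CC(=O)OC[C@H](O)CO
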